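**Retrosynthetic overview**
- C2–phenyl is cut last. The only stereocentre and ring B come from an enantioselective Rh-catalysed 1,4-addition of PhB(OH)2 to an achiral 6,8-dibenzylated 5,7-dihydroxychromone, so C2 sees no later step.
- Both ArCH2–C6/C8 links go back to aldehyde carbons. The benzylic C–O bonds of a tetraboracycle are removed by ionic hydrogenation.
- Key step: 5,7-dihydroxychromone, 2 × 2,3-dihydroxybenzaldehyde and 4 × PhB(OH)2 give two C–C bonds and four boron heterocycles in one operation. Two are dioxaborinines fused to ring A and two are dioxaboroles on the catechols.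
- Ring C, as the pyranone, comes from 2,4,6-trihydroxyacetophenone and one carbon of HC(OEt)3.
- Ring order: ring C first, then the four temporary boracycles together, which are opened again one step later. Ring A, ring B and both catechol rings are bought.

Assumption: the SMILES encodes the (2S)-flavanone (O1 > phenyl > C3 > H, counter-clockwise), and this enantiomer is the goal.

**Step 1**
Reactants: 1 2,4,6-trihydroxyacetophenone; 2 triethyl orthoformate
Product: 4 5,7-dihydroxy-4H-chromen-4-one, via 4-ethoxy-5,7-dihydroxychromenylium perchlorate 3 (not isolated)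
Conditions: HC(OEt)3 (6 equiv), 70% aq HClO4 (1.2 equiv), rt, 1 h; then H2O, 95 °C, 15 min
Reagents that add atoms: triethyl orthoformate CCOC(OCC)OCC; water O
Why: In this orthoformate/perchloric acid chromone synthesis (Claisen-type formylation and cyclodehydration), diethoxycarbenium formylates the acetyl enol, one of the two equivalent ortho-OH groups closes the ring to the 4-ethoxybenzopyrylium salt, and hot water hydrolyses that salt to the chromone, with no stereocentre formed.

**Step 2**
Reactants: 4 5,7-dihydroxy-4H-chromen-4-one; 5 2,3-dihydroxybenzaldehyde (2.2 equiv); 6 phenylboronic acid (4.4 equiv)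
Product: 8 chromone tetraboracycle [O5-B(Ph)-O-CH(Ar)-C6 plus O7-B(Ph)-O-CH(Ar)-C8; Ar = 2-phenyl-1,3,2-benzodioxaborol-4-yl; diastereomer mixture], via 2-phenyl-1,3,2-benzodioxaborole-4-carbaldehyde 7 (not isolated)
Conditions: EtCO2H (0.5 equiv), toluene, reflux, Dean–Stark, 24 h
Reagents that add atoms: 2,3-dihydroxybenzaldehyde O=Cc1cccc(O)c1O; phenylboronic acid OB(O)c1ccccc1
Why: Proposed new method: PhB(OH)2 first ties the catechol of 5 into dioxaborole 7 (which also frees the CHO from its internal hydrogen bond) and esterifies the phenols of 4; the aryl phenylboronate half-ester binds the aldehyde and delivers it to the ortho carbon through a six-membered transition state; each carbinol is locked at once as a 4H-1,3,2-dioxaborinine, so it cannot ionise and arylate a second chromone; fast B–O exchange lets the C6 carbinol sit on O5 while O7 templates C8; the closest known reaction type is the Nagata/Lau–Dufresne phenol–aldehyde–phenylboronic acid condensation to 1,3,2-benzodioxaborins, and the two new benzylic stereocentres form unselectively and are erased in step 3.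

**Step 3**
Reactants: 8 chromone tetraboracycle
Product: 9 6,8-bis(2,3-dihydroxybenzyl)-5,7-dihydroxy-4H-chromen-4-one
Conditions: Et3SiH (6 equiv), CF3CO2H (15 equiv), CH2Cl2, 0 °C to rt, 2 h; then 1 M aq HCl/THF, rt, 1 h
Reagents that add atoms: none
Why: In this ionic hydrogenation the acid ionises the doubly benzylic C–O(B) bonds to diarylmethyl cations of o-quinone methide type, these take hydride from Et3SiH far faster than the vinylogous-ester carbonyl of the chromone does, and aqueous acid then hydrolyses every B–O bond, which removes both benzylic stereocentres.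

**Step 4**
Reactants: 9 6,8-bis(2,3-dihydroxybenzyl)-5,7-dihydroxy-4H-chromen-4-one; 6 phenylboronic acid (6 equiv)
Product: 12 (2S)-6,8-bis(2,3-dihydroxybenzyl)-5,7-dihydroxyflavanone, via chromone bis(catechol phenylboronate) 10 (not isolated), via (2S)-flavanone bis(catechol phenylboronate) 11 (not isolated)
Conditions: [Rh(OH)(cod)]2 (2.5 mol %), (S)-MeO-F12-BIPHEP [(S)-6,6'-dimethoxy-2,2'-bis{bis(3,4,5-trifluorophenyl)phosphino}-1,1'-biphenyl] (5.5 mol %), toluene/THF 5:1, 40 °C, 16 h; then 1 M aq HCl/THF, 0 °C, 30 min
Reagents that add atoms: phenylboronic acid OB(O)c1ccccc1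
Why: In this Hayashi–Miyaura asymmetric 1,4-addition, excess PhB(OH)2 first masks both catechols as dioxaboroles (the water released feeds the catalytic cycle), the phenylrhodium bound to the (S)-biaryl diphosphine adds across C2=C3 on the same enone face that gives (S)-3-phenylcyclohexanone (mapping Cα to C3 and the ring CH2 to O1 keeps the descriptor, so C2 is S), the oxa-π-allyl rhodium enolate is protonated quickly by phenol or water, and the cold base-free acidic work-up strips boron without opening ring C.

**Compound list**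
1 | 2,4,6-trihydroxyacetophenone | CC(=O)c1c(O)cc(O)cc1O | starting material
2 | triethyl orthoformate | CCOC(OCC)OCC | starting material
3 | 4-ethoxy-5,7-dihydroxychromenylium perchlorate | CCOc1cc[o+]c2cc(O)cc(O)c12.[O-]Cl(=O)(=O)=O | intermediate
4 | 5,7-dihydroxy-4H-chromen-4-one | O=C1C=COc2cc(O)cc(O)c21 | intermediate
5 | 2,3-dihydroxybenzaldehyde | O=Cc1cccc(O)c1O | starting material
6 | phenylboronic acid | OB(O)c1ccccc1 | starting material
7 | 2-phenyl-1,3,2-benzodioxaborole-4-carbaldehyde | O=Cc1cccc2OB(c3ccccc3)Oc12 | intermediate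
8 | chromone tetraboracycle: chromone with O5–B(Ph)–O–CH(Ar)–C6 and O7–B(Ph)–O–CH(Ar)–C8 bridges (two fused 2-phenyl-4H-1,3,2-dioxaborinine rings), Ar = 2-phenyl-1,3,2-benzodioxaborol-4-yl, both benzylic CH centres unselective (diastereomer mixture) | O=C1C=COc2c3C(c4cccc5OB(c6ccccc6)Oc45)OB(c4ccccc4)Oc3c3C(c4cccc5OB(c6ccccc6)Oc45)OB(c4ccccc4)Oc3c12 | intermediate
9 | 6,8-bis(2,3-dihydroxybenzyl)-5,7-dihydroxy-4H-chromen-4-one | O=C1C=COc2c(Cc3cccc(O)c3O)c(O)c(Cc3cccc(O)c3O)c(O)c21 | intermediate
10 | 5,7-dihydroxy-6,8-bis[(2-phenyl-1,3,2-benzodioxaborol-4-yl)methyl]-4H-chromen-4-one | O=C1C=COc2c(Cc3cccc4OB(c5ccccc5)Oc34)c(O)c(Cc3cccc4OB(c5ccccc5)Oc34)c(O)c21 | intermediate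
11 | (2S)-5,7-dihydroxy-2-phenyl-6,8-bis[(2-phenyl-1,3,2-benzodioxaborol-4-yl)methyl]chroman-4-one | O=C1C[C@@H](c2ccccc2)Oc2c(Cc3cccc4OB(c5ccccc5)Oc34)c(O)c(Cc3cccc4OB(c5ccccc5)Oc34)c(O)c21 | intermediate
12 | (2S)-6,8-bis(2,3-dihydroxybenzyl)-5,7-dihydroxy-2-phenylchroman-4-one (CNP0059702.1) | O=C1C[C@@H](c2ccccc2)Oc2c(Cc3cccc(O)c3O)c(O)c(Cc3cccc(O)c3O)c(O)c21 | target

**Total step count:** 4. **Longest linear sequence:** 4 (1 → 4 → 8 → 9 → 12).

**Steps most likely to fail**

Step 2.
- Risk: ring A of the chromone is a weaker nucleophile than a simple phenol. The reaction may stop after one aldehyde. The doubly benzylic carbinol boronates may also ionise and arylate a second chromone, giving triarylmethanes.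
- Fallback: it sets out from 4 and 5 and comes back at 9, leaving out 8 and step 3. Aldehyde 5 is reduced with NaBH4 in MeOH to 2,3-dihydroxybenzyl alcohol F1. Chromone 4 is then heated with 2.5 equiv of it and ZnCl2 in dioxane. The o-quinone methide formed from the alcohol alkylates C6 and C8 by Friedel–Crafts attack and gives 9 directly.

Step 4.
- Risk: the free 5-OH/4-C=O pair can chelate rhodium as acetylacetonate does and slow transmetalation. The 5,7-dioxygenated chromone is a poor acceptor. β-Aryloxide elimination from the rhodium enolate would give the chalcone, which recloses as racemate.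
- Fallback: it sets out from 9 and comes back at 12. All six hydroxyls are capped with Ac2O/pyridine to give 6,8-bis(2,3-diacetoxybenzyl)-5,7-diacetoxy-4H-chromen-4-one F2, a more electrophilic acceptor that cannot chelate. The same asymmetric 1,4-addition of PhB(OH)2 gives (2S)-6,8-bis(2,3-diacetoxybenzyl)-5,7-diacetoxyflavanone F3. HCl in MeOH (made from AcCl, 0 °C to rt) removes the acetates under acidic conditions that leave C2 untouched.

Step 3.
- Risk: in CF3CO2H the chromone is partly protonated to a 4-hydroxypyrylium ion, so hydride could enter at C2 (chromanone) or deoxygenate C4. The acyl-deactivated ring A may also ionise slowly.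
- Fallback: it sets out from 8 and comes back at 9. Boron is removed under neutral conditions with pinacol (4.5 equiv, THF, rt) to give 6,8-bis[(2,3-dihydroxyphenyl)(hydroxy)methyl]-5,7-dihydroxy-4H-chromen-4-one F4. This is heated without purification with diethyl 2,6-dimethyl-1,4-dihydropyridine-3,5-dicarboxylate (3 equiv) in EtOH at 70 °C. Thermal loss of water gives the o-quinone methides, which are reduced by transfer hydrogenation with no strong acid present.

**Further compounds**
F1 | step 2 | 2,3-dihydroxybenzyl alcohol | OCc1cccc(O)c1O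
F2 | step 4 | 6,8-bis(2,3-diacetoxybenzyl)-5,7-diacetoxy-4H-chromen-4-one | O=C1C=COc2c(Cc3cccc(OC(C)=O)c3OC(C)=O)c(OC(C)=O)c(Cc3cccc(OC(C)=O)c3OC(C)=O)c(OC(C)=O)c21
F3 | step 4 | (2S)-6,8-bis(2,3-diacetoxybenzyl)-5,7-diacetoxyflavanone | O=C1C[C@@H](c2ccccc2)Oc2c(Cc3cccc(OC(C)=O)c3OC(C)=O)c(OC(C)=O)c(Cc3cccc(OC(C)=O)c3OC(C)=O)c(OC(C)=O)c21
F4 | step 3 | 6,8-bis[(2,3-dihydroxyphenyl)(hydroxy)methyl]-5,7-dihydroxy-4H-chromen-4-one | O=C1C=COc2c(C(O)c3cccc(O)c3O)c(O)c(C(O)c3cccc(O)c3O)c(O)c21
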